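## Structural features

The target is a flavone: benzene ring A is fused to the 4-pyranone ring C (a 4H-chromen-4-one), and phenyl ring B is attached at C2 through the single C2–C1' bond. The molecule is flat and achiral, so there is no stereocenter to set and none that neighbours another. Apart from C6, every position of the chromenone is substituted: methoxy at C3 and C7, hydroxyl at C5 and C8, and ring B is a 3',4',5'-trihydroxyphenyl (pyrogallol) unit. Two parts are fragile: the 5,8-dihydroxy pair is a para-hydroquinone that oxidises easily to the 5,8-quinone, and the pyrogallol ring autoxidises, fastest in base, so both must be uncovered last under reducing, non-basic conditions. The real difficulty is not the carbon skeleton but the regiochemistry of seven ring oxygens: two must stay methyl ethers while five end up free, and C8 must carry oxygen between C7 and C8a. The 5-hydroxyl is hydrogen-bonded to the C4 carbonyl, which sets O5 apart from all other oxygens: it alone can be dealkylated by chelation, and its phenoxide directs an oxidant to the para carbon C8. The key step uses the ortho relationship of O1 on C8a and the C4 carbonyl on C4a, with the C5 oxygen on the other side of C4a. This is the pattern left when a 3-alkoxy aryne accepts an oxygen nucleophile at its remote carbon and an acyl group at the carbon next to the alkoxy group.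

## Logic of the disconnections

19 ⇒ 18. Three benzyl O–CH2 bonds on ring B are restored; the skeleton is untouched. The pyrogallol must stay masked through the oxidation at C8. The gain is a ring B that is inert to base and oxidant. The forward step must deprotect under neutral, reducing conditions that spare both methyl ethers, the C2–C3 double bond and the hydroquinone.

18 ⇒ 16. The C8–O bond is cut. C8 is para to O5, so this oxygen can come from a para-selective phenoxide oxidation passing through 17. The gain is a ring A with C8–H and a 5,7-dioxygenation pattern, which a regioselective aryne addition can deliver. The forward step needs a free 5-hydroxyl, para over ortho (C6) selectivity, and ring B ethers that tolerate the oxidant.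

16 ⇒ 15. The O5–H bond is traced back to O5–CH3. In 15 the two ring A methoxy groups come from one symmetric phenol, and only the one peri to the C4 carbonyl can be removed by chelation. The gain is that ring A needs no protecting-group differentiation before ring C exists. The forward step must cleave one of three methyl ethers without touching three benzyl ethers.

15 ⇒ 6 + 12. The O1–C8a, C4a–C4 and O1–C2 bonds are cut together. These are exactly the bonds that join ring A to the C2–C3–C4 unit, so 15 divides into two fragments of similar size and ring C needs no separate construction. The forward step must place oxygen on the carbon of 13 remote from the methoxy group and the acyl carbon on the near one, pass through 14, and close ring C at the flavone oxidation level. The last point is why 12 carries a leaving group on its β-carbon.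

6 ⇒ 3 ⇒ 2 ⇒ 1. The O–S and C–Si bonds of 6 are cut, silicon is traced back to oxygen (through 5 and 4 to 3), and the C–Br bond of 2 to a C–H bond of 1. The ortho relationship of silicon and triflate is fixed by an ortho bromine. The gain is a commercial, symmetric phenol. The forward demand is monobromination next to the hydroxyl.

12 ⇒ 11 ⇒ 10 ⇒ 7 + 8. The acid is traced to its methyl ester 11, the C–Cl bond of 11 to the ketone of 10, and the bond between the ketone carbon and the methoxy-bearing carbon of 10 is cut to give 7 and 8 (through 9). 10 already holds every carbon at the right oxidation level, and ring B is bought complete. The forward steps need a crossed condensation without self-condensation of 8, and a ketone to vinyl chloride conversion that leaves the benzyl ethers intact.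

## Other disconnections considered

Alternative 1: The cut runs through ring B at C1'–C2' and C5'–C6', so ring B would be made from a furan and an alkyne.
- Forward key step: 3,4-bis(benzyloxy)furan A2 would add as the diene to the triple bond of 2-ethynyl-3,5,7,8-tetramethoxy-4H-chromen-4-one A3. Acid would then open the oxygen bridge with aromatisation to 2-[3,4-bis(benzyloxy)-5-hydroxyphenyl]-3,5,7,8-tetramethoxy-4H-chromen-4-one A1, the furan oxygen becoming the C5' hydroxyl.
- In its favour: the C8 oxygen is present in A3 from the start, so no late oxidation of a C8–H bond is needed. On this point the alternative is better than the chosen plan.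
- Against it here: ring B is the one part of the target that can be bought complete (as 7), so building it spends steps where none are needed. The differentiated C5' hydroxyl of A1 has no use when all three ring B oxygens end up free. A2 is an electron-rich, acid-sensitive diene that must be prepared. The bridge must open at the C2'–O bond and not the C5'–O bond, or a 2',3',4' pattern results. A1 carries four methyl ethers, of which those on O5 and O8 must go while those on O3 and O7 stay; O5 can be reached by chelation, but O8 has no such handle and would need an oxidative detour through the 5,8-quinone.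
- Comparison: structurally it solves the C8 problem early but creates a harder ether-differentiation problem late. Mechanistically the cycloaddition is about as predictable as the aryne addition, the cationic bridge opening less so than the ring closure of the chosen plan. In step economy it should be the longer route, since A2 and A3 each need several steps.

Alternative 2: The cut is the C5–C4a bond (with C8–C8a made one step earlier), so ring A would be built onto a finished pyranone.
- Forward key step: 3-methoxy-2-[3,4,5-tris(benzyloxy)phenyl]-4H-pyran-4-one A7, metalated at C6, would add to the ketone-like carbonyl of 3-methoxycyclobut-3-ene-1,2-dione A6 to give 4-hydroxy-3-methoxy-4-{5-methoxy-4-oxo-6-[3,4,5-tris(benzyloxy)phenyl]-4H-pyran-2-yl}cyclobut-2-en-1-one A5. Heating A5 would open the four-membered ring to a dienylketene, whose ketene carbon closes onto the pyranone carbon that becomes C4a; tautomerisation gives 5,8-dihydroxy-3,7-dimethoxy-2-[3,4,5-tris(benzyloxy)phenyl]-4H-chromen-4-one A4, the same compound as 18.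
- In its favour: the hydroquinone oxygens at C5 and C8 and the methoxy group at C7 are placed by construction, so neither a para-selective oxidation nor a selective demethylation is needed. On regiocontrol of ring A oxygenation the alternative is better than the chosen plan. The neutral thermal conditions are as compatible with benzyl ethers as the fluoride conditions of the chosen key step; on this point the two are equal.
- Against it here: A7 has to be made and then metalated next to the ring oxygen in the presence of its own enone carbonyl. A6 is a reactive squaric acid derivative that is not a routine stock reagent. The addition must occur at the correct one of its two carbonyls.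
- Comparison: structurally it reaches 18 with fewer selectivity questions. Mechanistically it relies on two consecutive electrocyclic events, against a polar addition, acyl shift and ring closure. In step economy the chosen plan should win, because its three starting materials are stock compounds and rings A and B are both bought intact, while the route to A5 needs a de novo pyranone.

Alternative 3: The cut is the C4–C4a bond alone; O1–C2 would be formed in a separate earlier step.
- Forward key step: (E)-3-(2,5-diisopropoxy-3-methoxyphenoxy)-2-methoxy-3-[3,4,5-tris(benzyloxy)phenyl]acrylic acid A9 would in principle come from 2,5-diisopropoxy-3-methoxyphenol A10 and 11 by addition–elimination and saponification. Activation (trifluoroacetic anhydride, or oxalyl chloride then SnCl4) would acylate the aryloxy ring at its only free ortho carbon to give 5,8-diisopropoxy-3,7-dimethoxy-2-[3,4,5-tris(benzyloxy)phenyl]-4H-chromen-4-one A8.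
- In its favour: the ring closure has no regiochemical choice, because only one ortho carbon is free and it is activated by three oxygens. On predictability of regiochemistry it is equal to or better than the aryne addition. The C8 oxygen is in place from the start. Isopropyl and benzyl ethers could fall together with BCl3 while the methyl ethers stay, so the endgame could be a single operation; on steps after the key step the alternative is better than the chosen plan.
- Against it here: A10 has three different oxygen substituents in a 1,2,3,5 arrangement and is not a stock compound, so the steps saved at the end are spent at the start. Only the alkene isomer with the carboxyl cis to the aryloxy group can close. The strongly acidic or Lewis-acidic activation threatens the isopropyl and benzyl ethers. The hindered phenol must first displace chloride from a deactivated, fully substituted acrylate.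
- Comparison: structurally it trades a late C–H oxidation for an early, laborious phenol synthesis. Mechanistically it is a classical electrophilic aromatic substitution. In step economy it forms in two operations (ether formation, then acylation) the bonds that the chosen key step forms in one, and its total length should be greater.

Key step: step 7

Remark on the chemistry: 11, 12 and 14 are drawn as Z isomers, but a mixture of alkene isomers is acceptable because ring C closes by addition–elimination; 10 is racemic at a labile carbon that becomes sp2 in step 5.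

## Route

Step 1
Reactants: 1 3,5-dimethoxyphenol
Product: 2 2-bromo-3,5-dimethoxyphenol
Conditions: NBS (1.0 equiv), CH2Cl2, −78 °C → rt; chromatography
Reagents that add atoms: N-bromosuccinimide, O=C1CCC(=O)N1Br
Why: Electrophilic aromatic bromination; in a non-polar solvent at low temperature NBS is delivered next to the free hydroxyl, and the two equivalent ortho positions are less hindered than C4 between the two methoxy groups, so monobromination at C2 should predominate.

Step 2
Reactants: 2 2-bromo-3,5-dimethoxyphenol
Product: 3 (2-bromo-3,5-dimethoxyphenoxy)trimethylsilane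
Conditions: HN(SiMe3)2, THF, 65 °C; concentrate
Reagents that add atoms: hexamethyldisilazane, C[Si](C)(C)N[Si](C)(C)C
Why: O-silylation of a phenol by a silazane; ammonia is the only by-product, so the crude silyl ether can be used directly.

Step 3
Reactants: 3 (2-bromo-3,5-dimethoxyphenoxy)trimethylsilane
Product: 6 3,5-dimethoxy-2-(trimethylsilyl)phenyl trifluoromethanesulfonate, via aryllithium 4 (not isolated), via lithium phenoxide 5 (not isolated)
Conditions: n-BuLi, THF, −100 → −78 °C; then Tf2O, −100 °C → rt
Reagents that add atoms: trifluoromethanesulfonic anhydride, O=S(=O)(OS(=O)(=O)C(F)(F)F)C(F)(F)F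
Why: Bromine–lithium exchange gives 4, which undergoes the retro-Brook 1,3-shift of silicon from oxygen to carbon because phenoxide 5 is more stable than the aryl anion; O-triflation of 5 gives the ortho-silylaryl triflate.

Step 4
Reactants: 7 methyl 3,4,5-tris(benzyloxy)benzoate; 8 methyl methoxyacetate
Product: 10 methyl 2-methoxy-3-oxo-3-[3,4,5-tris(benzyloxy)phenyl]propanoate (racemic), via lithium enolate 9 (not isolated)
Conditions: LiN(i-Pr)2 (2.2 equiv), 8 (2.2 equiv), THF, −78 °C; then 7, −78 → 0 °C; aq. NH4Cl
Reagents that add atoms: none
Why: Crossed Claisen condensation; 7 cannot enolise, enolate 9 is preformed so that self-condensation of 8 is suppressed, and the second equivalent of 9 deprotonates the β-keto ester and drives the equilibrium.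

Step 5
Reactants: 10 methyl 2-methoxy-3-oxo-3-[3,4,5-tris(benzyloxy)phenyl]propanoate
Product: 11 methyl (Z)-3-chloro-2-methoxy-3-[3,4,5-tris(benzyloxy)phenyl]acrylate
Conditions: (COCl)2, DMF, CH2Cl2, 0 °C; then ClCH2CH2Cl, 60 °C
Reagents that add atoms: oxalyl chloride, O=C(Cl)C(=O)Cl
Why: Vilsmeier-type deoxychlorination of a 1,3-dicarbonyl compound; the enol oxygen of 10 attacks the chloroiminium salt formed from DMF and oxalyl chloride, and chloride displaces DMF from the activated β-carbon by addition–elimination. The α-carbon has no second hydrogen, so no formylation can follow.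

Step 6
Reactants: 11 methyl (Z)-3-chloro-2-methoxy-3-[3,4,5-tris(benzyloxy)phenyl]acrylate
Product: 12 (Z)-3-chloro-2-methoxy-3-[3,4,5-tris(benzyloxy)phenyl]acrylic acid
Conditions: LiOH·H2O, THF/MeOH/H2O, rt; then 1 M HCl to pH 2
Reagents that add atoms: lithium hydroxide, [Li+].[OH-]
Why: Ester saponification; the β-carbon is deactivated towards hydroxide by the α-methoxy donor, and the absence of an α-hydrogen excludes elimination to an alkyne, so the vinyl chloride should survive.

Step 7
Reactants: 6 3,5-dimethoxy-2-(trimethylsilyl)phenyl trifluoromethanesulfonate; 12 (Z)-3-chloro-2-methoxy-3-[3,4,5-tris(benzyloxy)phenyl]acrylic acid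
Product: 15 3,5,7-trimethoxy-2-[3,4,5-tris(benzyloxy)phenyl]-4H-chromen-4-one, via 3,5-dimethoxybenzyne 13 (not isolated), via cesium ortho-acylphenoxide 14 (not isolated)
Conditions: CsF (4 equiv), 6 (1.5 equiv), THF, sealed tube, 125 °C
Reagents that add atoms: none
Why: Fluoride removes the silyl group of 6 with loss of triflate to give aryne 13 and converts 12 into its cesium carboxylate. The carboxylate oxygen adds to the aryne carbon remote from the neighbouring methoxy group (the future C8a), leaving the aryl anion on the carbon next to that methoxy group (the future C4a). This anion attacks the carbonyl of its own aryl ester through a four-membered alkoxide that opens to phenoxide 14, an anionic ortho-Fries-type acyl shift that forms the C4a–C4 bond. The phenoxide of 14 then adds to the chlorine-bearing β-carbon of the enone in a 6-endo-trig conjugate addition and chloride is expelled, which forms O1–C2 and closes ring C as the pyranone. The closest known reaction type is the insertion of arynes into the carbon–oxygen bond of carboxylic acids, with ring closure in the same flask to xanthones, chromanones and flavones. No stereocenter is formed, and the alkene geometry of 12 does not matter because the enolate formed on conjugate addition can rotate before chloride leaves. The step needs regioselective addition to the unsymmetrical aryne, secured by the inductively withdrawing methoxy group beside the triple bond, which makes the distal carbon the electrophilic one and stabilises the adjacent carbanion. It also needs acyl transfer to outrun protonation of the aryl anion, which the aprotic medium, excess CsF and high temperature should favour; benzyl and methyl ethers are inert to fluoride under these conditions.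

Step 8
Reactants: 15 3,5,7-trimethoxy-2-[3,4,5-tris(benzyloxy)phenyl]-4H-chromen-4-one
Product: 16 5-hydroxy-3,7-dimethoxy-2-[3,4,5-tris(benzyloxy)phenyl]-4H-chromen-4-one
Conditions: AlCl3 (3 equiv), MeCN, 0 °C → rt; then 1 M HCl, 50 °C
Reagents that add atoms: none
Why: Chelation-controlled ether cleavage; aluminium binds the C4 carbonyl and the peri oxygen O5 in a six-membered chelate, which activates only that methyl group towards chloride. The 3-methoxy group would need a less favourable five-membered chelate, the 7-methoxy and benzyl ethers are not chelated, and acetonitrile tempers the Lewis acid.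

Step 9
Reactants: 16 5-hydroxy-3,7-dimethoxy-2-[3,4,5-tris(benzyloxy)phenyl]-4H-chromen-4-one
Product: 18 5,8-dihydroxy-3,7-dimethoxy-2-[3,4,5-tris(benzyloxy)phenyl]-4H-chromen-4-one, via potassium chromen-8-yl sulfate 17 (not isolated)
Conditions: K2S2O8, aq. KOH, pyridine, 0 °C → rt; acidify, remove unchanged 16; then 2 M HCl, Na2SO3, 85 °C, under Ar
Reagents that add atoms: potassium persulfate, [K+].[K+].[O-]S(=O)(=O)OOS(=O)(=O)[O-]
Why: Elbs persulfate oxidation; the phenoxide of 16 attacks the peroxide oxygen through its para carbon C8, which is also activated by the 7-methoxy group, to give aryl sulfate 17. Acid hydrolysis of 17 releases the hydroquinone, and sulfite keeps it reduced.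

Step 10
Reactants: 18 5,8-dihydroxy-3,7-dimethoxy-2-[3,4,5-tris(benzyloxy)phenyl]-4H-chromen-4-one
Product: 19 5,8-dihydroxy-3,7-dimethoxy-2-(3,4,5-trihydroxyphenyl)-4H-chromen-4-one (5,8,3',4',5'-pentahydroxy-3,7-dimethoxyflavone)
Conditions: H2 (1 atm), Pd/C, THF/MeOH, rt; filter and concentrate under Ar
Reagents that add atoms: none
Why: Hydrogenolysis of aryl benzyl ethers under neutral, reducing conditions, so the hydroquinone and pyrogallol units are released without oxidation (any quinone formed earlier is reduced back); the methyl ethers and the chromenone C2–C3 double bond are expected to persist.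

## Compound list

1 | 3,5-dimethoxyphenol | COc1cc(O)cc(OC)c1 | starting material
2 | 2-bromo-3,5-dimethoxyphenol | COc1cc(O)c(Br)c(OC)c1 | intermediate
3 | (2-bromo-3,5-dimethoxyphenoxy)trimethylsilane | COc1cc(O[Si](C)(C)C)c(Br)c(OC)c1 | intermediate
4 | [2,4-dimethoxy-6-(trimethylsilyloxy)phenyl]lithium | [Li]c1c(OC)cc(OC)cc1O[Si](C)(C)C | intermediate (not isolated)
5 | lithium 3,5-dimethoxy-2-(trimethylsilyl)phenolate | [Li+].[O-]c1cc(OC)cc(OC)c1[Si](C)(C)C | intermediate (not isolated)
6 | 3,5-dimethoxy-2-(trimethylsilyl)phenyl trifluoromethanesulfonate | COc1cc(OC)c([Si](C)(C)C)c(OS(=O)(=O)C(F)(F)F)c1 | intermediate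
7 | methyl 3,4,5-tris(benzyloxy)benzoate | COC(=O)c1cc(OCc2ccccc2)c(OCc2ccccc2)c(OCc2ccccc2)c1 | starting material
8 | methyl methoxyacetate | COCC(=O)OC | starting material
9 | lithium 1,2-dimethoxyethen-1-olate (enolate of 8, geometry undefined) | [Li+].[O-]C(OC)=COC | intermediate (not isolated)
10 | methyl 2-methoxy-3-oxo-3-[3,4,5-tris(benzyloxy)phenyl]propanoate (racemic) | COC(=O)C(OC)C(=O)c1cc(OCc2ccccc2)c(OCc2ccccc2)c(OCc2ccccc2)c1 | intermediate
11 | methyl (Z)-3-chloro-2-methoxy-3-[3,4,5-tris(benzyloxy)phenyl]acrylate | CO/C(C(=O)OC)=C(\Cl)c1cc(OCc2ccccc2)c(OCc2ccccc2)c(OCc2ccccc2)c1 | intermediate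
12 | (Z)-3-chloro-2-methoxy-3-[3,4,5-tris(benzyloxy)phenyl]acrylic acid | CO/C(C(=O)O)=C(\Cl)c1cc(OCc2ccccc2)c(OCc2ccccc2)c(OCc2ccccc2)c1 | intermediate
13 | 3,5-dimethoxybenzyne (1,2-didehydro-3,5-dimethoxybenzene) | COC1=CC(OC)=CC#C1 | intermediate (not isolated)
14 | cesium 2-[(Z)-3-chloro-2-methoxy-3-[3,4,5-tris(benzyloxy)phenyl]prop-2-enoyl]-3,5-dimethoxyphenolate | [Cs+].[O-]c1cc(OC)cc(OC)c1C(=O)/C(OC)=C(/Cl)c1cc(OCc2ccccc2)c(OCc2ccccc2)c(OCc2ccccc2)c1 | intermediate (not isolated)
15 | 3,5,7-trimethoxy-2-[3,4,5-tris(benzyloxy)phenyl]-4H-chromen-4-one | COc1cc(OC)c2c(=O)c(OC)c(-c3cc(OCc4ccccc4)c(OCc4ccccc4)c(OCc4ccccc4)c3)oc2c1 | intermediate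
16 | 5-hydroxy-3,7-dimethoxy-2-[3,4,5-tris(benzyloxy)phenyl]-4H-chromen-4-one | COc1cc(O)c2c(=O)c(OC)c(-c3cc(OCc4ccccc4)c(OCc4ccccc4)c(OCc4ccccc4)c3)oc2c1 | intermediate
17 | potassium 5-hydroxy-3,7-dimethoxy-4-oxo-2-[3,4,5-tris(benzyloxy)phenyl]-4H-chromen-8-yl sulfate | COc1cc(O)c2c(=O)c(OC)c(-c3cc(OCc4ccccc4)c(OCc4ccccc4)c(OCc4ccccc4)c3)oc2c1OS(=O)(=O)[O-].[K+] | intermediate (not isolated)
18 | 5,8-dihydroxy-3,7-dimethoxy-2-[3,4,5-tris(benzyloxy)phenyl]-4H-chromen-4-one | COc1cc(O)c2c(=O)c(OC)c(-c3cc(OCc4ccccc4)c(OCc4ccccc4)c(OCc4ccccc4)c3)oc2c1O | intermediate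
19 | 5,8-dihydroxy-3,7-dimethoxy-2-(3,4,5-trihydroxyphenyl)-4H-chromen-4-one | COc1cc(O)c2c(=O)c(OC)c(-c3cc(O)c(O)c(O)c3)oc2c1O | target

## Step count and least certain steps

Total: 10 steps. Longest linear sequence: 7 steps (steps 4, 5, 6, 7, 8, 9, 10; the arm through steps 1, 2, 3 is equally long).

Step 7 (key step).
- Risk: the aryl anion formed after carboxylate addition may be protonated, by the carboxylic acid or by HF, before it attacks the ester carbonyl, so the sequence would stop at O-arylation. Acyl transfer is slowed because the receiving carbon lies between two oxygen substituents.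
- Fallback: sets out from 2 and 12 and returns at 15. 2 is esterified with 12 (EDC·HCl, DMAP, CH2Cl2) to 2-bromo-3,5-dimethoxyphenyl (Z)-3-chloro-2-methoxy-3-[3,4,5-tris(benzyloxy)phenyl]acrylate F1. Bromine–lithium exchange with n-BuLi in THF at −100 °C generates the same ortho-acyloxy aryl anion regiospecifically and without a proton source. The anionic Fries shift and aqueous work-up should give (Z)-3-chloro-1-(2-hydroxy-4,6-dimethoxyphenyl)-2-methoxy-3-[3,4,5-tris(benzyloxy)phenyl]prop-2-en-1-one F2, and K2CO3 in DMF at 60 °C closes ring C to 15.

Step 9.
- Risk: low conversion and oxidative degradation. The phenoxide of 16 is lipophilic and poorly soluble in the aqueous phase that holds the persulfate, and radical decomposition of persulfate competes with the slow ionic attack of a chelated, deactivated phenoxide.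
- Fallback: sets out from 15 and returns at 18. Iodination of 15 (N-iodosuccinimide, catalytic CF3CO2H, MeCN) should go to C8, the less hindered of the two activated positions of a 5,7-dimethoxychromenone, giving 8-iodo-3,5,7-trimethoxy-2-[3,4,5-tris(benzyloxy)phenyl]-4H-chromen-4-one F3. Miyaura borylation (B2pin2, Pd(dppf)Cl2, KOAc, dioxane, 90 °C) gives 3,5,7-trimethoxy-8-(4,4,5,5-tetramethyl-1,3,2-dioxaborolan-2-yl)-2-[3,4,5-tris(benzyloxy)phenyl]-4H-chromen-4-one F4. Oxidation (NaBO3·4H2O, THF/H2O) gives 8-hydroxy-3,5,7-trimethoxy-2-[3,4,5-tris(benzyloxy)phenyl]-4H-chromen-4-one F5, and AlCl3 in MeCN as in step 8 removes the 5-methyl group to give 18.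

Step 8.
- Risk: loss of benzyl ethers by Lewis-acid cleavage alongside the desired demethylation, because the ring B ethers are electron-rich and AlCl3 is in excess.
- Fallback: sets out from 15 and returns at 16, accepting full dealkylation. BCl3 (excess) in CH2Cl2 from −78 to 0 °C removes the three benzyl groups and the chelated 5-methyl group and leaves the 3- and 7-methoxy groups, giving 5-hydroxy-3,7-dimethoxy-2-(3,4,5-trihydroxyphenyl)-4H-chromen-4-one F6. Benzyl bromide (3 equiv) and K2CO3 in DMF at rt under Ar re-benzylate the three ring B hydroxyls selectively, since the chelated 5-hydroxyl is the least acidic and least nucleophilic phenol, and return 16.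

Step 5.
- Risk: sluggish deoxychlorination, because the hindered aryl ketone of 10 enolises poorly, and acid-promoted loss of benzyl groups on prolonged heating.
- Fallback: sets out from 8 and returns at 11. Base-mediated condensation of 8 with purchasable 3,4,5-tris(benzyloxy)benzaldehyde F7 (NaOMe, MeOH/THF, reflux) gives methyl (Z)-2-methoxy-3-[3,4,5-tris(benzyloxy)phenyl]acrylate F8. Chlorination of this enol ether at its β-carbon with N-chlorosuccinimide in CH2Cl2, followed by DBU (halogenation–dehydrohalogenation), gives 11.

Step 1.
- Risk: bromination para to the hydroxyl and twofold bromination, since all three free ring positions are activated by three oxygens.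
- Fallback: sets out from 1 and returns at 6 by carbamate-directed ortho-metalation. 1 and isopropyl isocyanate (Et3N, CH2Cl2) give 3,5-dimethoxyphenyl N-isopropylcarbamate F9. In situ N-silylation (TBSOTf, TMEDA), lithiation with n-BuLi at −78 °C between the carbamate and the methoxy group, and quenching with Me3SiCl give 3,5-dimethoxy-2-(trimethylsilyl)phenyl N-isopropylcarbamate F10. Et2NH and DBU in MeCN at 40 °C release 3,5-dimethoxy-2-(trimethylsilyl)phenol F11, and PhNTf2 converts it into 6.

## Further compounds

F1 | step 7 | 2-bromo-3,5-dimethoxyphenyl (Z)-3-chloro-2-methoxy-3-[3,4,5-tris(benzyloxy)phenyl]acrylate | CO/C(C(=O)Oc1cc(OC)cc(OC)c1Br)=C(\Cl)c1cc(OCc2ccccc2)c(OCc2ccccc2)c(OCc2ccccc2)c1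
F2 | step 7 | (Z)-3-chloro-1-(2-hydroxy-4,6-dimethoxyphenyl)-2-methoxy-3-[3,4,5-tris(benzyloxy)phenyl]prop-2-en-1-one | CO/C(C(=O)c1c(O)cc(OC)cc1OC)=C(\Cl)c1cc(OCc2ccccc2)c(OCc2ccccc2)c(OCc2ccccc2)c1
F3 | step 9 | 8-iodo-3,5,7-trimethoxy-2-[3,4,5-tris(benzyloxy)phenyl]-4H-chromen-4-one | COc1cc(OC)c2c(=O)c(OC)c(-c3cc(OCc4ccccc4)c(OCc4ccccc4)c(OCc4ccccc4)c3)oc2c1I
F4 | step 9 | 3,5,7-trimethoxy-8-(4,4,5,5-tetramethyl-1,3,2-dioxaborolan-2-yl)-2-[3,4,5-tris(benzyloxy)phenyl]-4H-chromen-4-one | COc1cc(OC)c2c(=O)c(OC)c(-c3cc(OCc4ccccc4)c(OCc4ccccc4)c(OCc4ccccc4)c3)oc2c1B1OC(C)(C)C(C)(C)O1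
F5 | step 9 | 8-hydroxy-3,5,7-trimethoxy-2-[3,4,5-tris(benzyloxy)phenyl]-4H-chromen-4-one | COc1cc(OC)c2c(=O)c(OC)c(-c3cc(OCc4ccccc4)c(OCc4ccccc4)c(OCc4ccccc4)c3)oc2c1O
F6 | step 8 | 5-hydroxy-3,7-dimethoxy-2-(3,4,5-trihydroxyphenyl)-4H-chromen-4-one | COc1cc(O)c2c(=O)c(OC)c(-c3cc(O)c(O)c(O)c3)oc2c1
F7 | step 5 | 3,4,5-tris(benzyloxy)benzaldehyde | O=Cc1cc(OCc2ccccc2)c(OCc2ccccc2)c(OCc2ccccc2)c1
F8 | step 5 | methyl (Z)-2-methoxy-3-[3,4,5-tris(benzyloxy)phenyl]acrylate | CO/C(C(=O)OC)=C\c1cc(OCc2ccccc2)c(OCc2ccccc2)c(OCc2ccccc2)c1
F9 | step 1 | 3,5-dimethoxyphenyl N-isopropylcarbamate | CC(C)NC(=O)Oc1cc(OC)cc(OC)c1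
F10 | step 1 | 3,5-dimethoxy-2-(trimethylsilyl)phenyl N-isopropylcarbamate | CC(C)NC(=O)Oc1cc(OC)cc(OC)c1[Si](C)(C)C
F11 | step 1 | 3,5-dimethoxy-2-(trimethylsilyl)phenol | COc1cc(O)c([Si](C)(C)C)c(OC)c1
A1 | alternative 1 | 2-[3,4-bis(benzyloxy)-5-hydroxyphenyl]-3,5,7,8-tetramethoxy-4H-chromen-4-one | COc1cc(OC)c2c(=O)c(OC)c(-c3cc(O)c(OCc4ccccc4)c(OCc4ccccc4)c3)oc2c1OC
A2 | alternative 1 | 3,4-bis(benzyloxy)furan | c1occ(OCc2ccccc2)c1OCc1ccccc1
A3 | alternative 1 | 2-ethynyl-3,5,7,8-tetramethoxy-4H-chromen-4-one | COc1cc(OC)c2c(=O)c(OC)c(C#C)oc2c1OC
A4 | alternative 2 | 5,8-dihydroxy-3,7-dimethoxy-2-[3,4,5-tris(benzyloxy)phenyl]-4H-chromen-4-one | COc1cc(O)c2c(=O)c(OC)c(-c3cc(OCc4ccccc4)c(OCc4ccccc4)c(OCc4ccccc4)c3)oc2c1O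
A5 | alternative 2 | 4-hydroxy-3-methoxy-4-{5-methoxy-4-oxo-6-[3,4,5-tris(benzyloxy)phenyl]-4H-pyran-2-yl}cyclobut-2-en-1-one (racemic) | COC1=CC(=O)C1(O)C1=CC(=O)C(OC)=C(c2cc(OCc3ccccc3)c(OCc3ccccc3)c(OCc3ccccc3)c2)O1
A6 | alternative 2 | 3-methoxycyclobut-3-ene-1,2-dione | COC1=CC(=O)C1=O
A7 | alternative 2 | 3-methoxy-2-[3,4,5-tris(benzyloxy)phenyl]-4H-pyran-4-one | COc1c(-c2cc(OCc3ccccc3)c(OCc3ccccc3)c(OCc3ccccc3)c2)occc1=O
A8 | alternative 3 | 5,8-diisopropoxy-3,7-dimethoxy-2-[3,4,5-tris(benzyloxy)phenyl]-4H-chromen-4-one | COc1cc(OC(C)C)c2c(=O)c(OC)c(-c3cc(OCc4ccccc4)c(OCc4ccccc4)c(OCc4ccccc4)c3)oc2c1OC(C)C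
A9 | alternative 3 | (E)-3-(2,5-diisopropoxy-3-methoxyphenoxy)-2-methoxy-3-[3,4,5-tris(benzyloxy)phenyl]acrylic acid | CO/C(C(=O)O)=C(/Oc1cc(OC(C)C)cc(OC)c1OC(C)C)c1cc(OCc2ccccc2)c(OCc2ccccc2)c(OCc2ccccc2)c1
A10 | alternative 3 | 2,5-diisopropoxy-3-methoxyphenol | COc1cc(OC(C)C)cc(O)c1OC(C)C
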